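**Plan**

- Retrosynthetic cuts, in order: the galloyl ester C–O bond at O3′; the O1′–C2′ aryl ether bond of ring F; the interflavan C4–C8′ bond; then, in the lower chain, C3′–C4′ (acetylide plus aldehyde), C4a′–C4′ (formylation) and C2′–C3′ (alkyne homologation).
- Forward: a 1,3-diarylpropyne carrying the ring D phenol is built from 3,5-bis(benzyloxy)phenol and 3,4,5-tris(benzyloxy)benzaldehyde. Benzylated (−)-epicatechin (rings A, C, B intact) is activated at C4 and joined to C8′. The alkyne becomes the Z-alkene and then the cis-epoxide. Ring F is the only ring formed and closes last, before galloylation and global hydrogenolysis.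
- Stereochemistry: C2 and C3 come from (−)-epicatechin. C4 is set in the Friedel–Crafts step by attack anti to the 3-benzyloxy group (4β). C2′ and C3′ come from catalyst-controlled epoxidation of the Z-alkene, C3′ directly and C2′ after inversion in the ring closure.
- Enabling feature: the ring D oxygen O1′ (on C8a′) sits ortho to both C4a′ (bearing the C4′ methylene) and C8′ (bearing the upper unit), and O1′–C2′ is a benzylic aryl ether cis to the C3′ oxygen. That is the outcome of rear-side attack of this phenol on C2′ of a cis-2′,3′-epoxide.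

Key step: step 13

Remark: the target is read as epicatechin-(4β→8)-epigallocatechin 3′-O-gallate (upper unit 2R,3R,4R with the C4 aryl trans to O3; lower unit 2′R,3′R; unprimed locants and rings A, C, B are the upper unit, primed locants and rings D, F, E the lower unit), and (S,S)-Mn(salen)Cl is assumed, by analogy with cis-β-methylstyrene and indene, to give the benzylic-S epoxide.

**Route**

Step 1
Reactants: 1 (−)-epicatechin
Product: 2 tetra-O-benzyl-(−)-epicatechin (all four phenols benzylated, 3-OH free)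
Conditions: BnBr (4.4 equiv), K2CO3, DMF, 0 °C → rt
Reagents that add atoms: benzyl bromide, BrCc1ccccc1
Why: Williamson etherification in which K2CO3 deprotonates only the four phenols, so the secondary 3-OH stays free and no stereocentre is touched.

Step 2
Reactants: 2 tetra-O-benzyl-(−)-epicatechin
Product: 3 penta-O-benzyl-(−)-epicatechin (3-O-benzyl ether of 2)
Conditions: NaH, BnBr, Bu4NI (cat.), THF/DMF, 0 °C → rt
Reagents that add atoms: benzyl bromide, BrCc1ccccc1
Why: Williamson etherification of the only remaining hydroxyl through its sodium alkoxide; with no free phenol left, base-induced C2 epimerisation through a quinone methide is excluded.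

Step 3
Reactants: 3 penta-O-benzyl-(−)-epicatechin
Product: 4 4β-(2-ethoxyethoxy)-penta-O-benzylepicatechin (C4 ether trans to the 3-benzyloxy group)
Conditions: DDQ, 2-ethoxyethanol, CH2Cl2, rt
Reagents that add atoms: 2-ethoxyethanol, CCOCCO
Why: Oxidative benzylic C–H etherification, known for benzylated flavan-3-ols: DDQ abstracts hydride from C4, the benzylic position conjugated with the 5,7-dioxygenated ring A, and the alcohol adds to the cation anti to the 3-benzyloxy group.

Step 4
Reactants: 5 3,5-bis(benzyloxy)phenol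
Product: 6 4,6-bis(benzyloxy)-2-hydroxybenzaldehyde
Conditions: MgCl2, Et3N, (CH2O)n, MeCN, reflux; 1 M HCl
Reagents that add atoms: paraformaldehyde (formaldehyde), C=O
Why: Magnesium phenoxide-directed ortho-formylation (Casnati–Skattebøl) delivers formaldehyde only next to the phenol oxygen, and the two ortho positions of 5 are equivalent.

Step 5
Reactants: 7 3,4,5-tris(benzyloxy)benzaldehyde
Product: 8 1,2,3-tris(benzyloxy)-5-ethynylbenzene
Conditions: dimethyl (1-diazo-2-oxopropyl)phosphonate, K2CO3, MeOH/THF, rt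
Reagents that add atoms: dimethyl (1-diazo-2-oxopropyl)phosphonate, CC(=O)C(=[N+]=[N-])P(=O)(OC)OC
Why: Seyferth–Gilbert homologation in the Ohira–Bestmann variant turns aryl aldehydes into terminal alkynes under carbonate conditions that leave benzyl ethers alone.

Step 6
Reactants: 8 1,2,3-tris(benzyloxy)-5-ethynylbenzene; 6 4,6-bis(benzyloxy)-2-hydroxybenzaldehyde
Product: 9 rac-1-[4,6-bis(benzyloxy)-2-hydroxyphenyl]-3-[3,4,5-tris(benzyloxy)phenyl]prop-2-yn-1-ol (used crude and cold)
Conditions: 8 (2.3 equiv), n-BuLi (2.2 equiv), THF, −78 °C; then 6, −78 → 0 °C; H2O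
Reagents that add atoms: none
Why: 1,2-Addition of a lithium acetylide to an aldehyde, one equivalent of acetylide being spent on the phenol (the alkyne is recovered); the carbinol centre is formed racemic and is removed in step 7.

Step 7
Reactants: 9 the propargylic carbinol
Product: 10 3,5-bis(benzyloxy)-2-{3-[3,4,5-tris(benzyloxy)phenyl]prop-2-yn-1-yl}phenol
Conditions: Et3SiH (5 equiv), CF3CO2H, CH2Cl2, −40 → 0 °C, slow addition of 9
Reagents that add atoms: none
Why: Ionic hydrogenation, in which acid ionises the benzylic and propargylic carbinol to an ortho-quinone methide-type cation that excess silane reduces at the benzylic carbon before arene nucleophiles can intercept it.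

Step 8
Reactants: 4 4β-(2-ethoxyethoxy)-penta-O-benzylepicatechin; 10 the propargyl phenol (2.5 equiv, surplus recovered)
Product: 11 alkyne phenol adduct: 10 carrying the penta-O-benzylepicatechin-4β-yl group at the ring carbon ortho to the hydroxyl (future C8′), the prop-2-ynyl chain on the other ortho carbon (future C4a′)
Conditions: Me3SiOTf (0.2 equiv), 4 Å sieves, CH2Cl2, −78 °C; Et3N
Reagents that add atoms: none
Why: Lewis acid-promoted Friedel–Crafts C4 arylation of a 4-alkoxyflavan, the standard interflavan bond construction: the ring A-stabilised cation is attacked by ring D at the carbon flanked by the small free hydroxyl and not at the one between two benzyloxy groups (paralleling the C8 over C6 preference of flavan-3-ol nucleophiles), from the face anti to the 3-benzyloxy group, which sets C4 as 4β.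

Step 9
Reactants: 11 alkyne phenol adduct
Product: 12 tert-butyldimethylsilyl ether of 11
Conditions: t-BuMe2SiOTf, 2,6-lutidine, CH2Cl2, 0 °C → rt
Reagents that add atoms: tert-butyldimethylsilyl trifluoromethanesulfonate, CC(C)(C)[Si](C)(C)OS(=O)(=O)C(F)(F)F
Why: Silylation with the triflate and lutidine caps even a phenol with two ortho substituents, masking it against oxidation in step 11 while staying removable with fluoride.

Step 10
Reactants: 12 silylated alkyne
Product: 13 Z-alkene: 12 with the chain reduced to (Z)-CH2–CH=CH–(3,4,5-tribenzyloxyphenyl)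
Conditions: H2 (1 atm), Pd/CaCO3 poisoned with Pb(OAc)2, quinoline, EtOAc, rt
Reagents that add atoms: none
Why: Lindlar semihydrogenation delivers H2 syn on poisoned palladium, stops at the Z-alkene and does not hydrogenolyse benzyl ethers.

Step 11
Reactants: 13 Z-alkene
Product: 14 (2′S,3′R)-cis-epoxide of 13 (silyl ether retained)
Conditions: (S,S)-Mn(salen)Cl (5 mol %; salen = N,N′-bis(3,5-di-tert-butylsalicylidene)cyclohexane-1,2-diamine dianion), mCPBA, N-methylmorpholine N-oxide, CH2Cl2, −78 °C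
Reagents that add atoms: 3-chloroperoxybenzoic acid, OOC(=O)c1cccc(Cl)c1
Why: Jacobsen–Katsuki epoxidation of a cis-disubstituted aryl alkene, in which the chiral oxomanganese salen species and not the remote upper unit selects the alkene face and so sets C2′ and C3′, the low-temperature peracid protocol limiting leakage to the trans-epoxide and sparing the electron-rich rings.

Step 12
Reactants: 14 silylated cis-epoxide
Product: 15 (2′S,3′R)-cis-epoxy phenol: free ring D hydroxyl flanked by the upper unit and by the cis-2,3-epoxy-3-(3,4,5-tribenzyloxyphenyl)propyl chain (taken on crude)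
Conditions: Bu4NF (1.2 equiv), AcOH (1.5 equiv), THF, −20 → 0 °C
Reagents that add atoms: none
Why: Fluoride cleaves the aryl O–Si bond and acetic acid protonates the phenoxide at once, so that base-induced 5-exo opening of the epoxide cannot compete.

Step 13
Reactants: 15 cis-epoxy phenol
Product: 16 deca-O-benzyl-epicatechin-(4β→8)-epigallocatechin with free 3′-hydroxyl
Conditions: (+)-camphorsulfonic acid (0.1 equiv), CH2Cl2, −40 → 0 °C
Reagents that add atoms: none
Why: The sulfonic acid protonates the oxirane oxygen, the benzylic C2′–O bond lengthens under the influence of ring E, and the ring D phenol oxygen on C8a′ attacks C2′ from the rear while the oxirane oxygen leaves to become the C3′ hydroxyl. The closest known reaction is the acid-promoted cyclisation of 2-(3-aryloxiranylmethyl)phenols to flavan-3-ols. Ring F closes in the 6-endo mode by forming O1′–C2′, the 5-exo alternative at C3′ lacking benzylic activation. C2′ is formed with inversion, so its configuration is dictated by the (2′S) epoxide carbon, and the cis-epoxide maps onto the 2′,3′-cis (2′R,3′R) ring with C3′ carried over unchanged. The step needs 6-endo regioselectivity and an SN2-like course; the first is secured by the aryl group on C2′, the second by the only moderate cation-stabilising power of the 3,4,5-tribenzyloxyphenyl ring (two meta oxygens and a flanked para oxygen), catalytic acid, a non-polar solvent and low temperature. Because the only free phenol is the one between C8′ and C4a′, closure can give nothing but the 4→8 connectivity.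

Step 14
Reactants: 16 dimer with free 3′-hydroxyl; 17 3,4,5-tris(benzyloxy)benzoic acid
Product: 18 trideca-O-benzyl-epicatechin-(4β→8)-epigallocatechin 3′-O-gallate
Conditions: DCC, DMAP, CH2Cl2, rt
Reagents that add atoms: none
Why: Steglich esterification acylates the only free hydroxyl, the C3′ alcohol, since the upper 3-oxygen is benzylated; no stereocentre is involved.

Step 15
Reactants: 18 fully benzylated gallate
Product: 19 epicatechin-(4β→8)-epigallocatechin 3′-O-gallate (target)
Conditions: H2 (1 atm), Pd(OH)2/C, THF/MeOH/H2O, rt; filtration, lyophilisation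
Reagents that add atoms: none
Why: Hydrogenolysis over Pd(OH)2/C removes all thirteen benzyl ethers under neutral conditions that leave the gallate ester and the acid-sensitive C4–C8′ bond intact.

**Compound list**

1 | (−)-epicatechin | O[C@@H]1Cc2c(O)cc(O)cc2O[C@@H]1c1ccc(O)c(O)c1 | starting material
2 | tetra-O-benzyl-(−)-epicatechin (3-OH free) | O[C@@H]1Cc2c(OCc9ccccc9)cc(OCc9ccccc9)cc2O[C@@H]1c1ccc(OCc9ccccc9)c(OCc9ccccc9)c1 | intermediate
3 | penta-O-benzyl-(−)-epicatechin | O(Cc9ccccc9)[C@@H]1Cc2c(OCc9ccccc9)cc(OCc9ccccc9)cc2O[C@@H]1c1ccc(OCc9ccccc9)c(OCc9ccccc9)c1 | intermediate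
4 | 4β-(2-ethoxyethoxy)-penta-O-benzylepicatechin | CCOCCO[C@H]1c2c(OCc9ccccc9)cc(OCc9ccccc9)cc2O[C@H](c2ccc(OCc9ccccc9)c(OCc9ccccc9)c2)[C@@H]1OCc9ccccc9 | intermediate
5 | 3,5-bis(benzyloxy)phenol | Oc1cc(OCc9ccccc9)cc(OCc9ccccc9)c1 | starting material
6 | 4,6-bis(benzyloxy)-2-hydroxybenzaldehyde | O=Cc1c(O)cc(OCc9ccccc9)cc1OCc9ccccc9 | intermediate
7 | 3,4,5-tris(benzyloxy)benzaldehyde | O=Cc1cc(OCc9ccccc9)c(OCc9ccccc9)c(OCc9ccccc9)c1 | starting material
8 | 1,2,3-tris(benzyloxy)-5-ethynylbenzene | C#Cc1cc(OCc9ccccc9)c(OCc9ccccc9)c(OCc9ccccc9)c1 | intermediate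
9 | rac-1-[4,6-bis(benzyloxy)-2-hydroxyphenyl]-3-[3,4,5-tris(benzyloxy)phenyl]prop-2-yn-1-ol | OC(C#Cc1cc(OCc9ccccc9)c(OCc9ccccc9)c(OCc9ccccc9)c1)c1c(O)cc(OCc9ccccc9)cc1OCc9ccccc9 | intermediate
10 | 3,5-bis(benzyloxy)-2-{3-[3,4,5-tris(benzyloxy)phenyl]prop-2-yn-1-yl}phenol | Oc1cc(OCc9ccccc9)cc(OCc9ccccc9)c1CC#Cc1cc(OCc9ccccc9)c(OCc9ccccc9)c(OCc9ccccc9)c1 | intermediate
11 | alkyne phenol adduct (upper unit 4β at C8′, free ring D hydroxyl) | Oc1c(CC#Cc2cc(OCc9ccccc9)c(OCc9ccccc9)c(OCc9ccccc9)c2)c(OCc9ccccc9)cc(OCc9ccccc9)c1[C@H]3c4c(OCc9ccccc9)cc(OCc9ccccc9)cc4O[C@H](c5ccc(OCc9ccccc9)c(OCc9ccccc9)c5)[C@@H]3OCc9ccccc9 | intermediate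
12 | tert-butyldimethylsilyl ether of 11 | CC(C)(C)[Si](C)(C)Oc1c(CC#Cc2cc(OCc9ccccc9)c(OCc9ccccc9)c(OCc9ccccc9)c2)c(OCc9ccccc9)cc(OCc9ccccc9)c1[C@H]3c4c(OCc9ccccc9)cc(OCc9ccccc9)cc4O[C@H](c5ccc(OCc9ccccc9)c(OCc9ccccc9)c5)[C@@H]3OCc9ccccc9 | intermediate
13 | Z-alkene silyl ether | CC(C)(C)[Si](C)(C)Oc1c(C/C=C\c2cc(OCc9ccccc9)c(OCc9ccccc9)c(OCc9ccccc9)c2)c(OCc9ccccc9)cc(OCc9ccccc9)c1[C@H]3c4c(OCc9ccccc9)cc(OCc9ccccc9)cc4O[C@H](c5ccc(OCc9ccccc9)c(OCc9ccccc9)c5)[C@@H]3OCc9ccccc9 | intermediate
14 | (2′S,3′R)-cis-epoxide silyl ether | CC(C)(C)[Si](C)(C)Oc1c(C[C@H]2O[C@H]2c6cc(OCc9ccccc9)c(OCc9ccccc9)c(OCc9ccccc9)c6)c(OCc9ccccc9)cc(OCc9ccccc9)c1[C@H]3c4c(OCc9ccccc9)cc(OCc9ccccc9)cc4O[C@H](c5ccc(OCc9ccccc9)c(OCc9ccccc9)c5)[C@@H]3OCc9ccccc9 | intermediate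
15 | (2′S,3′R)-cis-epoxy phenol (key-step precursor) | Oc1c(C[C@H]2O[C@H]2c6cc(OCc9ccccc9)c(OCc9ccccc9)c(OCc9ccccc9)c6)c(OCc9ccccc9)cc(OCc9ccccc9)c1[C@H]3c4c(OCc9ccccc9)cc(OCc9ccccc9)cc4O[C@H](c5ccc(OCc9ccccc9)c(OCc9ccccc9)c5)[C@@H]3OCc9ccccc9 | intermediate
16 | deca-O-benzyl-epicatechin-(4β→8)-epigallocatechin, free 3′-OH | O[C@@H]1Cc2c(OCc9ccccc9)cc(OCc9ccccc9)c([C@H]3c4c(OCc9ccccc9)cc(OCc9ccccc9)cc4O[C@H](c5ccc(OCc9ccccc9)c(OCc9ccccc9)c5)[C@@H]3OCc9ccccc9)c2O[C@@H]1c1cc(OCc9ccccc9)c(OCc9ccccc9)c(OCc9ccccc9)c1 | intermediate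
17 | 3,4,5-tris(benzyloxy)benzoic acid | OC(=O)c1cc(OCc9ccccc9)c(OCc9ccccc9)c(OCc9ccccc9)c1 | starting material
18 | trideca-O-benzyl-epicatechin-(4β→8)-epigallocatechin 3′-O-gallate | O=C(O[C@@H]1Cc2c(OCc9ccccc9)cc(OCc9ccccc9)c([C@H]3c4c(OCc9ccccc9)cc(OCc9ccccc9)cc4O[C@H](c5ccc(OCc9ccccc9)c(OCc9ccccc9)c5)[C@@H]3OCc9ccccc9)c2O[C@@H]1c1cc(OCc9ccccc9)c(OCc9ccccc9)c(OCc9ccccc9)c1)c1cc(OCc9ccccc9)c(OCc9ccccc9)c(OCc9ccccc9)c1 | intermediate
19 | epicatechin-(4β→8)-epigallocatechin 3′-O-gallate | O=C(O[C@@H]1Cc2c(O)cc(O)c([C@H]3c4c(O)cc(O)cc4O[C@H](c4ccc(O)c(O)c4)[C@@H]3O)c2O[C@@H]1c1cc(O)c(O)c(O)c1)c1cc(O)c(O)c(O)c1 | target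

**Count and risks**

Total steps: 15. Longest linear sequence: 11 steps (steps 4, 6 to 15 from 5; equally steps 1 to 3, 8 to 15 from 1).

Step 8. What may go wrong: attack of the C4 cation at the ring D carbon between the two benzyloxy groups, self-condensation of the donor through its own ring A, or acid-induced reaction of the propargyl phenol. Fallback: close ring F before the interflavan bond is made. Setting out from 10, silylation (t-BuMe2SiCl, imidazole, DMF) should give the aryl silyl ether F1 and semihydrogenation over Pd/CaCO3 poisoned with Pb(OAc)2 the Z-alkene F2. Epoxidation with (S,S)-Mn(salen)Cl, mCPBA and N-methylmorpholine N-oxide should then give the (2S,3R)-cis-epoxide F3, Bu4NF/AcOH the epoxy phenol F4, and camphorsulfonic acid the monomer penta-O-benzyl-(−)-epigallocatechin F5. Condensation of 4 with excess F5 under Me3SiOTf at −78 °C is the standard 4β→8 coupling, in which benzylated flavan-3-ols are known to react at C8. It comes back to the route at 16.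

Step 11. What may go wrong: insufficient face selection, leakage to the trans-epoxide through the stepwise radical pathway of the manganese oxo species on this electron-rich styrene, or oxidation of the phloroglucinol-type rings. Fallback: give up reagent control and use the chirality already in the molecule for separation. Setting out from 13, dimethyldioxirane (acetone/CH2Cl2, −20 °C) transfers oxygen in a concerted, metal-free step that keeps the cis geometry but is face-blind. It should give 14 together with the (2′R,3′S)-cis-epoxide diastereomer F6, which the upper unit makes a diastereomer and not an enantiomer and which is removed by chromatography (preparative HPLC if needed). The route is rejoined at 14.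

Step 13. What may go wrong: ionisation at C2′ that erodes inversion, 5-exo opening at C3′, or a hydride shift to the ketone, all favoured if the hindered phenol attacks slowly. Fallback: close the ring in the 2′,3′-trans series, where ionisation and rear-side attack converge on the same product, then invert C3′. Setting out from 13, thiyl radical-mediated isomerisation ((PhS)2 cat., hν, benzene) should give the E-alkene F7. Shi epoxidation with the enantiomer of the D-fructose-derived ketone and KHSO5 (K2CO3 buffer, MeCN/dimethoxymethane/water, 0 °C) should give the (2′S,3′S)-trans-epoxide F8, and Bu4NF/AcOH the trans-epoxy phenol F9. Camphorsulfonic acid, now usable without restraint, should close it to the 2′,3′-trans alcohol F10 (the gallocatechin-type lower unit, C2′ already correct). Dess–Martin periodinane gives the 3′-ketone F11, and LiBH(s-Bu)3 in THF at −78 °C adds hydride from the face opposite ring E, the established conversion of the catechin into the epicatechin series. It comes back to the route at 16.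

**Further compounds**

F1 | step 8 | tert-butyldimethylsilyl ether of 10 | CC(C)(C)[Si](C)(C)Oc1cc(OCc9ccccc9)cc(OCc9ccccc9)c1CC#Cc1cc(OCc9ccccc9)c(OCc9ccccc9)c(OCc9ccccc9)c1
F2 | step 8 | monomeric Z-alkene silyl ether | CC(C)(C)[Si](C)(C)Oc1cc(OCc9ccccc9)cc(OCc9ccccc9)c1C/C=C\c1cc(OCc9ccccc9)c(OCc9ccccc9)c(OCc9ccccc9)c1
F3 | step 8 | monomeric (2S,3R)-cis-epoxide silyl ether | CC(C)(C)[Si](C)(C)Oc1cc(OCc9ccccc9)cc(OCc9ccccc9)c1C[C@H]2O[C@H]2c1cc(OCc9ccccc9)c(OCc9ccccc9)c(OCc9ccccc9)c1
F4 | step 8 | monomeric (2S,3R)-cis-epoxy phenol | Oc1cc(OCc9ccccc9)cc(OCc9ccccc9)c1C[C@H]2O[C@H]2c1cc(OCc9ccccc9)c(OCc9ccccc9)c(OCc9ccccc9)c1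
F5 | step 8 | penta-O-benzyl-(−)-epigallocatechin (3-OH free) | O[C@@H]1Cc2c(OCc9ccccc9)cc(OCc9ccccc9)cc2O[C@@H]1c1cc(OCc9ccccc9)c(OCc9ccccc9)c(OCc9ccccc9)c1
F6 | step 11 | (2′R,3′S)-cis-epoxide silyl ether, diastereomer of 14 | CC(C)(C)[Si](C)(C)Oc1c(C[C@@H]2O[C@@H]2c6cc(OCc9ccccc9)c(OCc9ccccc9)c(OCc9ccccc9)c6)c(OCc9ccccc9)cc(OCc9ccccc9)c1[C@H]3c4c(OCc9ccccc9)cc(OCc9ccccc9)cc4O[C@H](c5ccc(OCc9ccccc9)c(OCc9ccccc9)c5)[C@@H]3OCc9ccccc9
F7 | step 13 | E-alkene silyl ether | CC(C)(C)[Si](C)(C)Oc1c(C/C=C/c2cc(OCc9ccccc9)c(OCc9ccccc9)c(OCc9ccccc9)c2)c(OCc9ccccc9)cc(OCc9ccccc9)c1[C@H]3c4c(OCc9ccccc9)cc(OCc9ccccc9)cc4O[C@H](c5ccc(OCc9ccccc9)c(OCc9ccccc9)c5)[C@@H]3OCc9ccccc9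
F8 | step 13 | (2′S,3′S)-trans-epoxide silyl ether | CC(C)(C)[Si](C)(C)Oc1c(C[C@@H]2O[C@H]2c6cc(OCc9ccccc9)c(OCc9ccccc9)c(OCc9ccccc9)c6)c(OCc9ccccc9)cc(OCc9ccccc9)c1[C@H]3c4c(OCc9ccccc9)cc(OCc9ccccc9)cc4O[C@H](c5ccc(OCc9ccccc9)c(OCc9ccccc9)c5)[C@@H]3OCc9ccccc9
F9 | step 13 | (2′S,3′S)-trans-epoxy phenol | Oc1c(C[C@@H]2O[C@H]2c6cc(OCc9ccccc9)c(OCc9ccccc9)c(OCc9ccccc9)c6)c(OCc9ccccc9)cc(OCc9ccccc9)c1[C@H]3c4c(OCc9ccccc9)cc(OCc9ccccc9)cc4O[C@H](c5ccc(OCc9ccccc9)c(OCc9ccccc9)c5)[C@@H]3OCc9ccccc9
F10 | step 13 | deca-O-benzyl-epicatechin-(4β→8)-gallocatechin (2′R,3′S), free 3′-OH | O[C@H]1Cc2c(OCc9ccccc9)cc(OCc9ccccc9)c([C@H]3c4c(OCc9ccccc9)cc(OCc9ccccc9)cc4O[C@H](c5ccc(OCc9ccccc9)c(OCc9ccccc9)c5)[C@@H]3OCc9ccccc9)c2O[C@@H]1c1cc(OCc9ccccc9)c(OCc9ccccc9)c(OCc9ccccc9)c1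
F11 | step 13 | 3′-ketone of the benzylated dimer (2′R) | O=C1Cc2c(OCc9ccccc9)cc(OCc9ccccc9)c([C@H]3c4c(OCc9ccccc9)cc(OCc9ccccc9)cc4O[C@H](c5ccc(OCc9ccccc9)c(OCc9ccccc9)c5)[C@@H]3OCc9ccccc9)c2O[C@@H]1c1cc(OCc9ccccc9)c(OCc9ccccc9)c(OCc9ccccc9)c1
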